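**Retrosynthetic overview**
- The strategy rests on the C9–C10 bond of the ten-membered carbocycle (C1–C10). It joins the ketone carbon C9 to the methyl-bearing carbon C10 of the E-C1=C10 enone. Taking C9=O back to C9–OH and cutting C9–C10 gives an (E)-C10 alkenyl iodide and a C9 aldehyde, to be joined by Ni/Cr on the fully oxygenated chain.
- Both oxiranes (C4–C5 fused, C7–C11 spiro) carry their CH2OAc on a fully substituted oxirane carbon, so each is the Sharpless epoxide of a primary allylic alcohol. C4 and C11 are both R, so one D-(−)-tartrate catalyst sets all four centres in a single double epoxidation of a diene-diol.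
- C4=C5 (C15 trans to C6) comes from an HWE reaction of an α-alkylated phosphonoacetate with a C5 aldehyde. C7=C11 (C12 cis to C8) comes from anti-carbomagnesiation of a 2-alkyn-1-ol with MeMgBr and capture by allyl bromide.
- The allyl CH=CH2 is the latent C9 aldehyde, so no second primary alcohol has to be told apart from C12–OH.
- Ring order: the two oxiranes together (step 12), the ten-membered ring (step 15), then C9–OH to the ketone (step 16).

Key step: step 15

Remark: germacrane numbering is used throughout (ring C1–C10, C14 = Me on C10, C15 on C4, C11–C13 on C7, C9' = terminal CH2 of the allyl group). The C7 descriptor switches between R and S only because the CIP rank of C8 changes. Step 15 is assumed to give both C9 epimers, which are carried on together.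

**Step 1**
Reactants: 1 pent-3-yn-1-ol
Product: 3 (E)-4-iodopent-3-en-1-ol, via bis-zirconocene alkenyl alkoxide 2 (not isolated)
Conditions: Cp2ZrHCl (2.5 equiv), THF, rt → 40 °C; then I2, THF, −78 → 0 °C
Reagents that add atoms: iodine, II
Why: After O–H metalation, syn-hydrozirconation under an equilibrating excess of Zr–H should place zirconium on the less hindered, methyl-bearing C10, and iodinolysis with retention then gives the E-iodide (I trans to C2).

**Step 2**
Reactants: 3 (E)-4-iodopent-3-en-1-ol
Product: 4 (E)-2,5-diiodopent-2-ene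
Conditions: I2, PPh3, imidazole, CH2Cl2, 0 °C, dark
Reagents that add atoms: iodine, II
Why: Appel-type iodination displaces the alkoxyphosphonium group at the primary carbon C3 by SN2 and leaves the alkenyl iodide untouched.

**Step 3**
Reactants: 5 triethyl phosphonoacetate; 4 (E)-2,5-diiodopent-2-ene
Product: 7 ethyl (5E)-2-(diethoxyphosphoryl)-6-iodohept-5-enoate (racemic at C4), via sodium phosphonoacetate carbanion 6 (not isolated)
Conditions: 5 (1.5 equiv), NaH, THF–DMF, 0 °C; then 4, 50 °C
Reagents that add atoms: none
Why: SN2 alkylation of the soft stabilised carbanion occurs only at the sp3 C–I bond, the excess of 5 holds back dialkylation, and the racemic C4 centre disappears in step 10.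

**Step 4**
Reactants: 8 but-3-yn-1-ol
Product: 9 tert-butyl(but-3-yn-1-yloxy)dimethylsilane
Conditions: TBSCl, imidazole, CH2Cl2, 0 °C → rt
Reagents that add atoms: tert-butyldimethylsilyl chloride, CC(C)(C)[Si](C)(C)Cl
Why: Standard silylation masks the C5 hydroxyl against the organometallic reagents of steps 5 and 6.

**Step 5**
Reactants: 9 tert-butyl(but-3-yn-1-yloxy)dimethylsilane
Product: 11 5-[(tert-butyldimethylsilyl)oxy]pent-2-yn-1-ol, via lithium acetylide 10 (not isolated)
Conditions: n-BuLi, THF, −78 °C; (CH2O)n, −78 °C → rt
Reagents that add atoms: paraformaldehyde (reacts as formaldehyde), C=O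
Why: Hydroxymethylation of the lithium acetylide adds C12 and creates the propargylic alcohol that directs step 6.

**Step 6**
Reactants: 11 5-[(tert-butyldimethylsilyl)oxy]pent-2-yn-1-ol
Product: 13 (2E)-3-{2-[(tert-butyldimethylsilyl)oxy]ethyl}-2-methylhexa-2,5-dien-1-ol (C12H2OH cis to the allyl group C8; methyl cis to C6), via oxamagnesacycle 12 (not isolated)
Conditions: MeMgBr (3.5 equiv), CuI (20 mol %), Et2O–toluene, −20 °C → rt; then allyl bromide (5 equiv), 0 °C → rt
Reagents that add atoms: methylmagnesium bromide, C[Mg]Br; allyl bromide, C=CCBr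
Why: In the copper-catalysed anti-carbomagnesiation of a 2-alkyn-1-ol the magnesium alkoxide steers methyl to C11 and magnesium to C7 within a five-membered chelate, so copper-catalysed allylation with retention puts C8 cis to C12.

**Step 7**
Reactants: 13 dienol
Product: 14 (2E)-3-{2-[(tert-butyldimethylsilyl)oxy]ethyl}-2-methylhexa-2,5-dien-1-yl acetate
Conditions: Ac2O, pyridine, DMAP (cat.), CH2Cl2, 0 °C → rt
Reagents that add atoms: acetic anhydride, CC(=O)OC(C)=O
Why: Acetylation covers C12–OH during the C5 oxidation with a group that the reduction of step 11 removes at no extra cost.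

**Step 8**
Reactants: 14 silyl ether acetate
Product: 15 (2E)-3-(2-hydroxyethyl)-2-methylhexa-2,5-dien-1-yl acetate
Conditions: HF·pyridine, pyridine, THF, 0 °C → rt
Reagents that add atoms: none
Why: Buffered fluoride desilylation spares the allylic acetate, and acetyl migration is geometrically excluded because C12 and C6 are trans on the alkene.

**Step 9**
Reactants: 15 hydroxy acetate
Product: 16 (2E)-2-methyl-3-(2-oxoethyl)hexa-2,5-dien-1-yl acetate (C5 aldehyde)
Conditions: Dess–Martin periodinane, NaHCO3, CH2Cl2, 0 °C; used at once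
Reagents that add atoms: none
Why: Buffered Dess–Martin oxidation is neutral enough to deliver a β,γ-unsaturated aldehyde without moving C7=C11 into conjugation.

**Step 10**
Reactants: 7 phosphonate; 16 C5 aldehyde
Product: 18 ethyl (2E,5E)-7-acetoxy-2-[(3E)-4-iodopent-3-en-1-yl]-6-methyl-5-(prop-2-en-1-yl)hepta-2,5-dienoate, via sodium phosphonate carbanion 17 (not isolated)
Conditions: 7, NaH, THF, 0 °C; then 16, −78 → 0 °C
Reagents that add atoms: none
Why: In the Horner–Wadsworth–Emmons olefination, reversible addition should funnel through the less crowded oxaphosphetane so that CO2Et (C15) ends trans to C6 (C3 and C6 cis); the preformed salt leaves no free base for the aldehyde, and any geometric isomer is removed by chromatography here or at 19.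

**Step 11**
Reactants: 18 iodo trienoate
Product: 19 (2E,5E)-2-[(3E)-4-iodopent-3-en-1-yl]-6-methyl-5-(prop-2-en-1-yl)hepta-2,5-diene-1,7-diol
Conditions: DIBAL-H (6 equiv), CH2Cl2, −78 °C; Rochelle salt
Reagents that add atoms: none
Why: 1,2-Reduction of the enoate and reductive removal of the acetate free both allylic alcohols (C15–OH, C12–OH) in one operation, while alkenyl iodide and isolated alkenes are inert at −78 °C.

**Step 12**
Reactants: 19 diene-diol
Product: 21 (4R,5R,7R,11R)-bis-epoxy diol (C4–C5 oxirane with C3 and C6 cis; C7–C11 oxirane with C8 and C12 cis), via C4–C5 monoepoxide 20 (not isolated)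
Conditions: Ti(OiPr)4 (40 mol %), D-(−)-DET (50 mol %), TBHP (5 equiv, decane), 4 Å MS, CH2Cl2, −25 °C
Reagents that add atoms: tert-butyl hydroperoxide, CC(C)(C)OO
Why: In the double Katsuki–Sharpless epoxidation D-(−)-tartrate gives the 2R-type epoxy alcohol at both carbinol-bearing carbons (C4 and C11); the alkene geometries are transferred stereospecifically to C5 and C7; a facial error at one alkene becomes a separable diastereomer; and the unactivated allyl and iodoalkene π bonds do not react.

**Step 13**
Reactants: 21 bis-epoxy diol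
Product: 22 (4R,5R,7R,11R)-bis-epoxy diacetate bearing the C7 allyl group
Conditions: Ac2O, Et3N, DMAP (cat.), CH2Cl2, 0 °C
Reagents that add atoms: acetic anhydride, CC(=O)OC(C)=O
Why: Mild acylation installs both final acetates and blocks Payne rearrangement of the epoxy alcohols.

**Step 14**
Reactants: 22 bis-epoxy diacetate
Product: 24 (4R,5R,7S,11R)-iodo aldehyde bis-epoxide diacetate, via vicinal diol 23 (not isolated)
Conditions: OsO4 (2 mol %), NaIO4 (4 equiv), 2,6-lutidine, dioxane–H2O (3:1), 0 °C → rt
Reagents that add atoms: osmium tetroxide, O=[Os](=O)(=O)=O; sodium periodate (re-oxidant), [Na+].[O-]I(=O)(=O)=O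
Why: In the Lemieux–Johnson cleavage the monosubstituted C9=C9' bond is the only unhindered, electron-rich alkene left, the hindered iodine-bearing C1=C10 bond is deactivated toward osmylation, and the lutidine buffer protects the β,γ-epoxy aldehyde.

**Step 15**
Reactants: 24 iodo aldehyde bis-epoxide diacetate
Product: 27 9-hydroxy macrocycle (both C9 epimers usable; 9R drawn), via alkenylchromium(III) species 25 (not isolated), via chromium(III) alkoxide 26 (not isolated)
Conditions: CrCl2 (10 equiv), NiCl2 (2 mol % of Cr), degassed DMSO–THF (3:1), 24 added by syringe pump to ca. 2 mM, rt; aq. sodium serinate work-up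
Reagents that add atoms: none
Why: Ni(0), formed from NiCl2 by Cr(II), inserts into the C10–I bond with retention and passes the alkenyl group to chromium, and the alkenylchromium 25 adds to the C9 aldehyde to give alkoxide 26, which is hydrolysed to 27. The closest known reaction type is the intramolecular Nozaki–Hiyama–Kishi coupling of an alkenyl iodide with an aldehyde, which has been used for ten-membered and larger rings. The ten-membered carbocycle closes in a 10-exo-trig mode at the C9 carbonyl, aided by slow addition at high dilution and by two turn elements in the chain, the C4–C5 oxirane that holds C3 and C6 cis and the quaternary C7. The only new stereocentre, C9, is set by the macrocyclic transition state alone and needs no control because step 16 erases it. The step needs selectivity for the aldehyde over two acetates and two oxiranes, which the low basicity and aldehyde preference of organochromium(III) should supply, and no allylic acetate or vinyl oxirane remains for Ni(0) or Cr(II) to ionise because both alkenes were epoxidised first. The E geometry of C1=C10 is carried over unchanged from 3.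

**Step 16**
Reactants: 27 9-hydroxy macrocycle
Product: 28 target, (1(10)E,4R,5R,7S,11R)-12,15-diacetoxy-4,5:7,11-diepoxygermacr-1(10)-en-9-one
Conditions: Dess–Martin periodinane, NaHCO3, CH2Cl2, 0 °C → rt
Reagents that add atoms: none
Why: Buffered Dess–Martin oxidation converges both allylic carbinol epimers on the enone under neutral conditions, so C8–H is never deprotonated and the C7–C11 oxirane of the β,γ-epoxy ketone stays closed.

**Compound list**
1 | pent-3-yn-1-ol | CC#CCCO | starting material
2 | bis-zirconocene alkenyl alkoxide | C/C(=C\CCO[Zr](Cl)(C1C=CC=C1)C1C=CC=C1)[Zr](Cl)(C1C=CC=C1)C1C=CC=C1 | intermediate (not isolated)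
3 | (E)-4-iodopent-3-en-1-ol | C/C(I)=C\CCO | intermediate
4 | (E)-2,5-diiodopent-2-ene | C/C(I)=C\CCI | intermediate
5 | triethyl phosphonoacetate | CCOC(=O)CP(=O)(OCC)OCC | starting material
6 | sodium phosphonoacetate carbanion | CCOC(=O)[CH-]P(=O)(OCC)OCC.[Na+] | intermediate (not isolated)
7 | ethyl (5E)-2-(diethoxyphosphoryl)-6-iodohept-5-enoate | CCOC(=O)C(CC/C=C(\C)I)P(=O)(OCC)OCC | intermediate
8 | but-3-yn-1-ol | C#CCCO | starting material
9 | tert-butyl(but-3-yn-1-yloxy)dimethylsilane | C#CCCO[Si](C)(C)C(C)(C)C | intermediate
10 | lithium acetylide of 9 | [Li]C#CCCO[Si](C)(C)C(C)(C)C | intermediate (not isolated)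
11 | 5-[(tert-butyldimethylsilyl)oxy]pent-2-yn-1-ol | OCC#CCCO[Si](C)(C)C(C)(C)C | intermediate
12 | oxamagnesacycle (Mg on C7, O on C12) | CC1=C(CCO[Si](C)(C)C(C)(C)C)[Mg]OC1 | intermediate (not isolated)
13 | (2E)-3-{2-[(tert-butyldimethylsilyl)oxy]ethyl}-2-methylhexa-2,5-dien-1-ol | OC/C(C)=C(\CC=C)CCO[Si](C)(C)C(C)(C)C | intermediate
14 | acetate of 13 | CC(=O)OC/C(C)=C(\CC=C)CCO[Si](C)(C)C(C)(C)C | intermediate
15 | (2E)-3-(2-hydroxyethyl)-2-methylhexa-2,5-dien-1-yl acetate | CC(=O)OC/C(C)=C(\CC=C)CCO | intermediate
16 | (2E)-2-methyl-3-(2-oxoethyl)hexa-2,5-dien-1-yl acetate | CC(=O)OC/C(C)=C(\CC=C)CC=O | intermediate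
17 | sodium carbanion of 7 | CCOC(=O)[C-](CC/C=C(\C)I)P(=O)(OCC)OCC.[Na+] | intermediate (not isolated)
18 | ethyl (2E,5E)-7-acetoxy-2-[(3E)-4-iodopent-3-en-1-yl]-6-methyl-5-(prop-2-en-1-yl)hepta-2,5-dienoate | CCOC(=O)/C(CC/C=C(\C)I)=C/C/C(CC=C)=C(\C)COC(C)=O | intermediate
19 | (2E,5E)-2-[(3E)-4-iodopent-3-en-1-yl]-6-methyl-5-(prop-2-en-1-yl)hepta-2,5-diene-1,7-diol | OC/C(CC/C=C(\C)I)=C/C/C(CC=C)=C(\C)CO | intermediate
20 | (4R,5R)-C4–C5 monoepoxide of 19 | OC[C@@]1(CC/C=C(\C)I)O[C@@H]1C/C(CC=C)=C(\C)CO | intermediate (not isolated)
21 | (4R,5R,7R,11R)-bis-epoxy diol | OC[C@@]1(CC/C=C(\C)I)O[C@@H]1C[C@@]2(CC=C)O[C@]2(C)CO | intermediate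
22 | (4R,5R,7R,11R)-bis-epoxy diacetate with C7 allyl | CC(=O)OC[C@@]1(CC/C=C(\C)I)O[C@@H]1C[C@@]2(CC=C)O[C@]2(C)COC(C)=O | intermediate
23 | C9,C9'-diol of 22 (epimers at C9) | CC(=O)OC[C@@]1(CC/C=C(\C)I)O[C@@H]1C[C@@]2(CC(O)CO)O[C@]2(C)COC(C)=O | intermediate (not isolated)
24 | (4R,5R,7S,11R)-iodo aldehyde bis-epoxide diacetate | CC(=O)OC[C@@]1(CC/C=C(\C)I)O[C@@H]1C[C@@]2(CC=O)O[C@]2(C)COC(C)=O | intermediate
25 | C10 alkenylchromium(III) dichloride | CC(=O)OC[C@@]1(CC/C=C(\C)[Cr](Cl)Cl)O[C@@H]1C[C@@]2(CC=O)O[C@]2(C)COC(C)=O | intermediate (not isolated)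
26 | macrocyclic C9 chromium(III) alkoxide | CC(=O)OC[C@]12CC/C=C(\C)[C@H](O[Cr](Cl)Cl)C[C@]3(C[C@H]1O2)O[C@]3(C)COC(C)=O | intermediate (not isolated)
27 | 9-hydroxy macrocycle (9R drawn, either epimer serves) | CC(=O)OC[C@]12CC/C=C(\C)[C@H](O)C[C@]3(C[C@H]1O2)O[C@]3(C)COC(C)=O | intermediate
28 | (1(10)E,4R,5R,7S,11R)-12,15-diacetoxy-4,5:7,11-diepoxygermacr-1(10)-en-9-one | CC(=O)OC[C@]12CC/C=C(\C)C(=O)C[C@]3(C[C@H]1O2)O[C@]3(C)COC(C)=O | target

**Totals**
- Total step count: 16.
- Longest linear sequence: 13 steps (steps 4–16, from but-3-yn-1-ol).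

**Three steps most likely to fail**

*Step 15.*
- Oligomerisation may outrun closure of the strained ten-membered ring.
- Cr(III) and chloride may open the fully substituted C7–C11 oxirane.
- The β,γ-epoxy aldehyde may undergo β-elimination before the C–C bond forms.

The fallback keeps the C9–C10 closure but turns it from a carbonyl addition into a neutral acyl cross-coupling that gives the enone directly. Setting out from 24, buffered Pinnick oxidation (NaClO2, NaH2PO4, 2-methylbut-2-ene) would give the carboxylic acid F1. This is not stored, so that it cannot lactonise onto the oxirane, and is coupled at once with thiophenol (EDC, cat. DMAP) to the S-phenyl thioester F2. Palladium-catalysed iodine–tin exchange with hexamethylditin then gives the (E)-alkenylstannane F3. A high-dilution Liebeskind–Srogl-type ketone synthesis (Pd2(dba)3, tri-2-furylphosphine, copper(I) diphenylphosphinate, THF) joins C9 to C10 and comes back to the route at the target 28, replacing steps 15 and 16.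

*Step 6.*
- Methyl transfer to the internal alkyne may be sluggish.
- Capture of the hindered alkenylmagnesium may be incomplete, or protonation may intervene. The excess Grignard reagent needed for the first event also consumes allyl bromide.

The fallback separates the two C–C bond formations and makes C7–C8 by palladium catalysis. Setting out from 11, the carbomagnesiation is driven to completion on its own and quenched with iodine, the best-established trap for such chelates. This gives the (Z)-iodo allylic alcohol F4, which can be freed from protonated or regioisomeric material. A Stille coupling with allyltributylstannane (Pd2(dba)3, AsPh3, CuI, DMF) then replaces iodine by allyl with retention and comes back to the route at 13.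

*Step 10.*
- The carbanion may shift C7=C11 into conjugation with the C5 aldehyde or enolise it.
- The α-branched phosphonate may erode the preference for C15 trans to C6.

The fallback replaces the charged phosphonate carbanion by a neutral, salt-free stabilised ylide. Setting out from 4, alkylation of commercial (carbethoxymethylene)triphenylphosphorane in refluxing acetonitrile would give the phosphonium iodide F5. Aqueous NaOH/CH2Cl2 converts it into the α-alkyl ylide F6. A Wittig reaction of F6 with aldehyde 16 in CH2Cl2 at rt, with no external base present, should favour the E-enoate and comes back to the route at 18.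

**Further compounds**
F1 | step 15 | (4R,5R,7S,11R)-iodo carboxylic acid bis-epoxide diacetate (C9 acid) | CC(=O)OC[C@@]1(CC/C=C(\C)I)O[C@@H]1C[C@@]2(CC(=O)O)O[C@]2(C)COC(C)=O
F2 | step 15 | S-phenyl C9 thioester of F1 | CC(=O)OC[C@@]1(CC/C=C(\C)I)O[C@@H]1C[C@@]2(CC(=O)Sc3ccccc3)O[C@]2(C)COC(C)=O
F3 | step 15 | (E)-C10 trimethylstannyl S-phenyl thioester | CC(=O)OC[C@@]1(CC/C=C(\C)[Sn](C)(C)C)O[C@@H]1C[C@@]2(CC(=O)Sc3ccccc3)O[C@]2(C)COC(C)=O
F4 | step 6 | (2Z)-5-[(tert-butyldimethylsilyl)oxy]-3-iodo-2-methylpent-2-en-1-ol | OC/C(C)=C(\I)CCO[Si](C)(C)C(C)(C)C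
F5 | step 10 | [(5E)-1-ethoxy-6-iodo-1-oxohept-5-en-2-yl]triphenylphosphonium iodide | CCOC(=O)C(CC/C=C(\C)I)[P+](c1ccccc1)(c1ccccc1)c1ccccc1.[I-]
F6 | step 10 | ethyl (5E)-6-iodo-2-(triphenyl-λ5-phosphanylidene)hept-5-enoate | CCOC(=O)C(CC/C=C(\C)I)=P(c1ccccc1)(c1ccccc1)c1ccccc1
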